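# Chebulic acid by an intramolecular Diels–Alder reaction with a sacrificial cyclohexene

## Structural features

1. Chebulic acid is a 3,4-dihydroisocoumarin. A benzene ring (C4a, C5–C8, C8a; OH on C5, C6 and C7, H on C8) is fused through C4a–C8a to a six-membered δ-lactone C1(=O)–O2–C3–C4.
2. C3 carries a carboxyl group and C4 carries a succinic acid residue, C1′H(CO2H)–C2′H2–CO2H, so three free acids stand beside the lactone.
3. The stereocentres C3, C4 and C1′ (all S) are contiguous methines. The C3 carboxyl and the C4 side chain are trans on the lactone ring, and C1′ lies outside every ring.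
4. C4 is benzylic and peri to the C5 oxygen. The arene is therefore di-ortho-substituted where the chain is attached, and any bond formation at C4 is crowded.
5. The fragile parts are the pyrogallol unit (oxidation, base), C3–H and C1′–H (both α to carboxyl, epimerisable), the lactone acyl–oxygen bond, and the very polar free triacid. The last step must therefore be neutral.
6. The real difficulty is the triad C3/C4/C1′, including the acyclic C1′. It must be set in relative and absolute sense with no later base-mediated correction.
7. The key step exploits one feature. The carboxyl carbon on C3 and the carboxyl carbon on C2′ are 1,6-related through C3–C4–C1′–C2′. Joined by a C=C they give a cyclohexene fused to the lactone at C3–C4. This ring is a complete Diels–Alder retron: O2 sits on one diene terminus, the arene sits on the dienophile, and the unit C1–C8a–C4a serves as tether. The target configuration corresponds to O2, aryl and carboxyl all-trans on that ring, which is the E,E-endo outcome.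
8. In one sentence: an auxiliary-steered intramolecular Diels–Alder reaction of a butadienyl 2-(acryloyl)benzoate closes the lactone and a sacrificial cyclohexene and sets all three stereocentres at once. This is not the conjugate addition/lactonisation plan that would be drawn first.

## Logic of the disconnections

**19 ⇒ 18.**
- Cut: the three phenolic O–H groups are traced back to O–CH2Ph bonds on O5, O6 and O7.
- Reason: the pyrogallol is the most oxidisable part and must be masked while ozone and chlorite are used.
- Gain: the end game becomes one neutral operation.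
- Demand: 18 may hold no other reducible group, and the release must touch none of the three C–H stereocentres.

**18 ⇒ 17 ⇒ 15.**
- Cut: the carboxyl carbon on C3 and the carboxyl carbon on C2′ are reconnected by a C=C bond, which the forward steps cleave.
- Reason: this is the only pairing of two carboxyl groups that gives a six-membered ring with its alkene opposite the C4–C1′ bond.
- Gain: two of the three acids vanish and the acyclic C1′ becomes a ring stereocentre. The flexible chain becomes a trans-fused tricycle with O2, aryl and carboxyl all equatorial.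
- Demand: the cleavage must prefer a 1,2-disubstituted alkene over a tris(benzyloxy)arene. The α-acyloxy aldehyde in 17 must reach 18 without enolisation.

**15 ⇒ 13.**
- Cut: the C1′-carboxyl is traced back to an acyl–N bond to 4.
- Reason: the imide is the only two-point binding site of the precursor, so a Lewis acid activates the dienophile and nothing else, and 4 supplies the absolute control.
- Gain: no chiral catalyst has to find one carbonyl among eight oxygen atoms.
- Demand: the exocyclic acyl–N bond must be cleaved in the presence of the lactone.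

**13 ⇒ 12 (key).**
- Cut: C3–C4 and C1′–C2′.
- Reason: these are the two σ-bonds of the Diels–Alder retron, and C3–C4 is also a ring bond of the lactone.
- Gain: two rings and three contiguous stereocentres go back to an achiral-chain triene. Its only stereochemical information is two E double bonds and the stereocentre of 4.
- Labels in 12: the diene carbons are D1 (O-bearing) to D4, and the dienophile carbons are Cβ (aryl-bearing) and Cα.
- Demand: fused-mode closure, the imide-endo/tether-exo transition state, and one alkene face.

**12 ⇒ 8 + 9.**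
- Cut: the acyl–oxygen bond C1–O2.
- Reason: all four diene carbons and O2 come from 9 in one operation.
- Gain: a commodity C4 aldehyde replaces a built-up diene.
- Demand: O-acylation of the extended enolate with E geometry. The route must also avoid any stage at which a carboxylate stands next to the Michael acceptor carbon C4.

**8 ⇒ 7 ⇒ 3 + 6.**
- Cut: the aryl–vinyl bond C4a–C4, together with the O–tert-butyl bond that masks the acid during the coupling.
- Reason: the gallate ring and the C3 acrylate unit are both available as such.
- Gain: full convergence.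
- Demand: coupling at a di-ortho-substituted, electron-rich iodide with E selectivity, followed by acidic release of the acid.

**6 ⇒ 4 + 5, and 3 ⇒ 2 ⇒ 1.**
- Cut: the acyl–N bond, the C–I bond and the ester O–C bond.
- Reason and gain: each leads to a commercial compound.
- Demand: mono-iodination, which the equivalence of the two free ring positions makes regiochemically trivial.

## Other disconnections considered

**Alternative 1:** (the first idea) The cut is C4–C1′ with the heterocycle already in place. The forward key step is conjugate addition of a chiral succinate enolate to C4 of benzyl 5,6,7-tris(benzyloxy)isocoumarin-3-carboxylate A1, followed by protonation at C3.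
- In A1, C4 is the β-carbon of an acrylate and also the β-carbon of an enol ester. The ring oxygen pushes electron density to the very position that should accept it, while the lactone carbonyl C1 stays open to the enolate.
- C4 is shielded by the peri C5 substituent.
- The three stereocentres would arise from three separate events: enolate face, acceptor face and protonation.
- Protonation of the C3 enolate anti to the new C4 substituent should place the C3 ester cis to the side chain, the wrong relation. A base-mediated correction would follow on a compound with two epimerisable centres.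
- The chosen plan sets the triad in one suprafacial event.

**Alternative 2:** The cut is C4–C1′ by a [3,3] shift. The forward key step is the Ireland–Claisen rearrangement of the cinnamyl benzyl succinate A2 to the pentenoic acid A3. Dihydroxylation of the vinyl group, lactonisation and oxidation of the primary alcohol would follow.
- The rearrangement sets only C4 and C1′.
- A2 has no stereocentre, so an external chiral controller would be needed.
- The unsymmetrical succinate has two enolisable methylene groups.
- The di-ortho-substituted aryl terminus should weaken the chair preference.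
- C3 would be set later by dihydroxylation of a monosubstituted alkene next to a branched centre, a weak substrate class for reagent control.
- Extra redox steps would follow, so step economy and stereochemical economy are both lower.

**Alternative 3:** The cut reconnects the carboxyl carbons on C3 and on C1′ instead, which gives a cyclopentanone. The forward key step starts from (R)-4-(tert-butyldimethylsilyloxy)cyclopent-2-enone A4. The aryl cuprate derived from 3 would add to it, and the enolate would be alkylated with a haloacetate to give cyclopentanone A5. The ketone C1–C5 bond would then be cleaved.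
- Mapping the target onto this ring shows that it needs the aryl group and the acetate arm cis (2,3-cis, 3,4-trans).
- The tandem addition/alkylation, and any equilibration α to the ketone, should give the all-trans A5. That compound maps onto the C1′ epimer of the target.
- A cuprate with two ortho substituents is a poor donor.
- The cleavage needs enolisation towards the carbon β to the silyloxy group, which invites elimination.
- The cyclohexene reconnection has the opposite property: its natural all-trans outcome is the target configuration.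

Key step: step 7

Assumptions:
- The SMILES is read as 3S,4S in the ring and S at C1′, with the C3 carboxyl trans to the C4 side chain.
- Compounds 1, 4, 5 and 9 are taken as commercial, and 9 as its E isomer.

## Steps

Step 1
Reactants: 1 3,4,5-tris(benzyloxy)benzoic acid
Product: 2 tert-butyl 3,4,5-tris(benzyloxy)benzoate
Conditions: tert-butyl 2,2,2-trichloroacetimidate, BF3·OEt2 (cat.), CH2Cl2/cyclohexane, rt
Reagents that add atoms: tert-butyl 2,2,2-trichloroacetimidate, CC(C)(C)OC(=N)C(Cl)(Cl)Cl
Why: Acid-catalysed O-alkylation of a carboxylic acid by a trichloroacetimidate (tert-butyl cation transfer), to which the aryl benzyl ethers are inert. The tert-butyl ester survives palladium and bicarbonate and is later removed by acid, so no carboxylate is ever formed next to the acceptor carbon C4.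

Step 2
Reactants: 2 tert-butyl 3,4,5-tris(benzyloxy)benzoate
Product: 3 tert-butyl 3,4,5-tris(benzyloxy)-2-iodobenzoate
Conditions: NIS, TFA (cat.), MeCN, rt, dark
Reagents that add atoms: N-iodosuccinimide, O=C1CCC(=O)N1I
Why: Electrophilic aromatic iodination. The two free positions are equivalent, and each is ortho and para to a benzyloxy group. The first iodine hinders and deactivates the ring against a second substitution.

Step 3
Reactants: 4 (4S)-4-benzyl-1,3-oxazolidin-2-one; 5 acryloyl chloride
Product: 6 (4S)-3-acryloyl-4-benzyl-1,3-oxazolidin-2-one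
Conditions: Et3N, LiCl, BHT (trace), THF, −20 °C to rt
Reagents that add atoms: none
Why: N-acylation of an oxazolidinone under soft deprotonation (LiCl/Et3N); the stereocentre is not involved. Low temperature and a radical inhibitor hold back polymerisation of the acryloyl unit.

Step 4
Reactants: 3 tert-butyl 3,4,5-tris(benzyloxy)-2-iodobenzoate; 6 (4S)-3-acryloyl-4-benzyl-1,3-oxazolidin-2-one
Product: 7 tert-butyl 3,4,5-tris(benzyloxy)-2-{(1E)-3-[(4S)-4-benzyl-2-oxo-1,3-oxazolidin-3-yl]-3-oxoprop-1-en-1-yl}benzoate
Conditions: Pd(OAc)2 (cat.), nBu4NCl, NaHCO3, DMF, 75 °C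
Reagents that add atoms: none
Why: Mizoroki–Heck reaction under ligand-free phase-transfer conditions. Oxidative addition of the iodide, syn insertion at the unsubstituted acrylimide terminus and syn β-hydride elimination give the E alkene. Bicarbonate is too weak to harm the imide, the ester or the ethers.

Step 5
Reactants: 7 tert-butyl 3,4,5-tris(benzyloxy)-2-{(1E)-3-[(4S)-4-benzyl-2-oxo-1,3-oxazolidin-3-yl]-3-oxoprop-1-en-1-yl}benzoate
Product: 8 3,4,5-tris(benzyloxy)-2-{(1E)-3-[(4S)-4-benzyl-2-oxo-1,3-oxazolidin-3-yl]-3-oxoprop-1-en-1-yl}benzoic acid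
Conditions: TFA/CH2Cl2 (1:4), 0 °C to rt
Reagents that add atoms: none
Why: Acidolysis (E1) of a tert-butyl ester; aryl benzyl ethers, imide and alkene tolerate short exposure to dilute TFA. The acid stays protonated throughout, which holds back its intramolecular oxa-Michael addition to C4.

Step 6
Reactants: 8 3,4,5-tris(benzyloxy)-2-{(1E)-3-[(4S)-4-benzyl-2-oxo-1,3-oxazolidin-3-yl]-3-oxoprop-1-en-1-yl}benzoic acid; 9 (E)-but-2-enal (crotonaldehyde)
Product: 12 (1E)-buta-1,3-dien-1-yl 3,4,5-tris(benzyloxy)-2-{(1E)-3-[(4S)-4-benzyl-2-oxo-1,3-oxazolidin-3-yl]-3-oxoprop-1-en-1-yl}benzoate, via acid chloride 10 (not isolated), via potassium dienolate 11 (not isolated)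
Conditions: (COCl)2, DMF (cat.), CH2Cl2, 0 °C to rt, evaporate; separately 9, KOtBu, THF, −78 °C; add 10, −78 °C
Reagents that add atoms: oxalyl chloride, O=C(Cl)C(=O)Cl (Cl of 10); potassium tert-butoxide, CC(C)(C)[O-].[K+] (K of 11)
Why: Vilsmeier-catalysed acid chloride formation is followed by O-acylation of an extended potassium enolate, at which the hard acyl chloride reacts on oxygen. γ-Deprotonation of the dominant s-trans conformer of 9 places O and D3 anti, so the E dienyl ester should prevail. Any Z isomer is removed by chromatography and could not reach the cycloaddition geometry in any case.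

Step 7
Reactants: 12 (1E)-buta-1,3-dien-1-yl 3,4,5-tris(benzyloxy)-2-{(1E)-3-[(4S)-4-benzyl-2-oxo-1,3-oxazolidin-3-yl]-3-oxoprop-1-en-1-yl}benzoate
Product: 13 (4S)-4-benzyl-3-{[(1S,4aR,10bS)-8,9,10-tris(benzyloxy)-6-oxo-1,2,4a,10b-tetrahydro-6H-benzo[c]chromen-1-yl]carbonyl}-1,3-oxazolidin-2-one
Conditions: Me2AlCl (3 equiv), CH2Cl2 (0.005 M), −40 to 0 °C; then 1 M HCl
Reagents that add atoms: none
Why: Excess Me2AlCl turns the imide, the only two-point binding site of 12, into the cationic AlMe2 chelate (both C=O syn, enoyl unit s-cis), and this LUMO-lowered dienophile undergoes a concerted, asynchronous, suprafacial [4+2] cycloaddition with the dienyl ester that forms C3–C4 (D1 to Cβ, the more advanced bond) and C1′–C2′ (Cα to D4). The closest known reaction type is the aluminium-promoted type 1 intramolecular Diels–Alder reaction of trienes that end in an N-enoyl oxazolidinone; 1-acyloxybutadienes are established dienes and ester-tethered variants are known, though slower. The δ-lactone closes in the fused mode across the four-atom tether O2–C1–C8a–C4a (six-membered, through the C3–C4 bond) and the cyclohexene closes as the six-membered cycloaddition ring, while the bridged mode (D1 to Cα) would have to span 1,3-positions of the new ring with the same short, sp2-rich tether and is out of reach, so the tether and not the weak acyloxy donor fixes the regiochemistry. C4 and C1′ come out with aryl and carbonyl trans because the E alkene adds suprafacially. C3 follows from the E dienyl geometry together with the imide-endo, tether-exo transition state, which gives the trans ring fusion with O2 cis to the carbonyl group; complexation strengthens the endo preference and the flat benzoate tether supports it, because it then extends away from the diene with the enol ester near its preferred anti C=C–O–C(=O) arrangement instead of being folded under D2. The absolute sense is set by the benzyl group of the (S)-auxiliary, which covers the Cα-Re face of the chelate, so the diene adds to the Cα-Si face and gives 1S,10bS,4aR (C1′ S, C4 S, C3 S of the target); the two rotamers about C4a–C4 offer opposite alkene faces to the ester arm and interconvert in a fast pre-equilibrium, so the auxiliary chooses between them. The two ortho substituents already hold the alkene nearly perpendicular to the arene, so the p orbital at C4 points along the arene plane towards the ester arm and little conjugation is lost on the way to the transition state. The price is that the ester must reach its less favoured E rotamer and that the acyloxy group sits on the diene terminus where it cannot assist; chelate activation and high dilution are meant to pay for this.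

Step 8
Reactants: 13 (4S)-4-benzyl-3-{[(1S,4aR,10bS)-8,9,10-tris(benzyloxy)-6-oxo-1,2,4a,10b-tetrahydro-6H-benzo[c]chromen-1-yl]carbonyl}-1,3-oxazolidin-2-one
Product: 15 (1S,4aR,10bS)-8,9,10-tris(benzyloxy)-6-oxo-1,2,4a,10b-tetrahydro-6H-benzo[c]chromene-1-carboxylic acid, via peroxy acid 14 (not isolated)
Conditions: LiOH, H2O2, THF/H2O (3:1), 0 °C; Na2SO3; then HCl to pH 3
Reagents that add atoms: hydrogen peroxide, OO (O–O of 14; one O stays in 15)
Why: Hydroperoxide cleavage of an N-acyl oxazolidinone, in which the α-effect nucleophile attacks the exocyclic imide carbonyl while the lactone carbonyl is deactivated by the para benzyloxy donor. Sulfite is added before acidification, so the peroxy acid is reduced as its anion and cannot epoxidise the alkene. C1 bears its carbonyl group equatorially, so there is no drive to epimerise.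

Step 9
Reactants: 15 (1S,4aR,10bS)-8,9,10-tris(benzyloxy)-6-oxo-1,2,4a,10b-tetrahydro-6H-benzo[c]chromene-1-carboxylic acid
Product: 17 (2S)-2-[(3S,4S)-5,6,7-tris(benzyloxy)-3-formyl-1-oxo-3,4-dihydro-1H-isochromen-4-yl]-4-oxobutanoic acid, via ozonide 16 (not isolated)
Conditions: O3, CH2Cl2, −78 °C (Sudan III end point); Me2S, −78 °C to rt
Reagents that add atoms: ozone, [O-][O+]=O
Why: Ozonolysis (Criegee mechanism). The 1,2-disubstituted alkene is the most reactive π bond, the arene is tempered by the lactone carbonyl, and the dye stops the ozone supply at the end point. The neutral reductive work-up avoids enolisation of the new α-acyloxy aldehyde at C3.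

Step 10
Reactants: 17 (2S)-2-[(3S,4S)-5,6,7-tris(benzyloxy)-3-formyl-1-oxo-3,4-dihydro-1H-isochromen-4-yl]-4-oxobutanoic acid
Product: 18 (2S)-2-[(3S,4S)-5,6,7-tris(benzyloxy)-3-carboxy-1-oxo-3,4-dihydro-1H-isochromen-4-yl]butanedioic acid (5,6,7-tri-O-benzylchebulic acid)
Conditions: NaClO2, NaH2PO4, 2-methyl-2-butene, tBuOH/H2O, 0 °C to rt
Reagents that add atoms: sodium chlorite, [Na+].[O-]Cl=O
Why: Pinnick oxidation of both aldehydes at about pH 4, where neither C3 nor C1′ enolises. The excess alkene intercepts hypochlorous acid before it can chlorinate the free ring position C8.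

Step 11
Reactants: 18 (2S)-2-[(3S,4S)-5,6,7-tris(benzyloxy)-3-carboxy-1-oxo-3,4-dihydro-1H-isochromen-4-yl]butanedioic acid
Product: 19 chebulic acid, (2S)-2-[(3S,4S)-3-carboxy-5,6,7-trihydroxy-1-oxo-3,4-dihydro-1H-isochromen-4-yl]butanedioic acid
Conditions: H2 (1 atm), 10% Pd/C, THF/MeOH, rt
Reagents that add atoms: none
Why: Hydrogenolysis of three aryl benzyl ethers under neutral conditions. No other reducible group is left, the C3–O2 bond is not benzylic, and none of the stereocentres is touched. Filtration and evaporation under inert gas spare the pyrogallol.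

## Compound list

1 | 3,4,5-tris(benzyloxy)benzoic acid | OC(=O)c1cc(OCc2ccccc2)c(OCc2ccccc2)c(OCc2ccccc2)c1 | starting material
2 | tert-butyl 3,4,5-tris(benzyloxy)benzoate | CC(C)(C)OC(=O)c1cc(OCc2ccccc2)c(OCc2ccccc2)c(OCc2ccccc2)c1 | intermediate
3 | tert-butyl 3,4,5-tris(benzyloxy)-2-iodobenzoate | CC(C)(C)OC(=O)c1cc(OCc2ccccc2)c(OCc2ccccc2)c(OCc2ccccc2)c1I | intermediate
4 | (4S)-4-benzyl-1,3-oxazolidin-2-one | O=C1N[C@@H](Cc2ccccc2)CO1 | starting material
5 | acryloyl chloride | C=CC(=O)Cl | starting material
6 | (4S)-3-acryloyl-4-benzyl-1,3-oxazolidin-2-one | C=CC(=O)N1[C@@H](Cc2ccccc2)COC1=O | intermediate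
7 | tert-butyl 3,4,5-tris(benzyloxy)-2-{(1E)-3-[(4S)-4-benzyl-2-oxo-1,3-oxazolidin-3-yl]-3-oxoprop-1-en-1-yl}benzoate | CC(C)(C)OC(=O)c1cc(OCc2ccccc2)c(OCc2ccccc2)c(OCc2ccccc2)c1/C=C/C(=O)N3[C@@H](Cc4ccccc4)COC3=O | intermediate
8 | 3,4,5-tris(benzyloxy)-2-{(1E)-3-[(4S)-4-benzyl-2-oxo-1,3-oxazolidin-3-yl]-3-oxoprop-1-en-1-yl}benzoic acid | OC(=O)c1cc(OCc2ccccc2)c(OCc2ccccc2)c(OCc2ccccc2)c1/C=C/C(=O)N3[C@@H](Cc4ccccc4)COC3=O | intermediate
9 | (E)-but-2-enal (crotonaldehyde) | C/C=C/C=O | starting material
10 | 3,4,5-tris(benzyloxy)-2-{(1E)-3-[(4S)-4-benzyl-2-oxo-1,3-oxazolidin-3-yl]-3-oxoprop-1-en-1-yl}benzoyl chloride | ClC(=O)c1cc(OCc2ccccc2)c(OCc2ccccc2)c(OCc2ccccc2)c1/C=C/C(=O)N3[C@@H](Cc4ccccc4)COC3=O | intermediate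
11 | potassium (1E)-buta-1,3-dien-1-olate | [K+].[O-]/C=C/C=C | intermediate
12 | (1E)-buta-1,3-dien-1-yl 3,4,5-tris(benzyloxy)-2-{(1E)-3-[(4S)-4-benzyl-2-oxo-1,3-oxazolidin-3-yl]-3-oxoprop-1-en-1-yl}benzoate | C=C/C=C/OC(=O)c1cc(OCc2ccccc2)c(OCc2ccccc2)c(OCc2ccccc2)c1/C=C/C(=O)N3[C@@H](Cc4ccccc4)COC3=O | intermediate
13 | (4S)-4-benzyl-3-{[(1S,4aR,10bS)-8,9,10-tris(benzyloxy)-6-oxo-1,2,4a,10b-tetrahydro-6H-benzo[c]chromen-1-yl]carbonyl}-1,3-oxazolidin-2-one | C3C[C@H](C(=O)N4[C@@H](Cc8ccccc8)COC4=O)[C@H]1c2c(cc(OCc5ccccc5)c(OCc6ccccc6)c2OCc7ccccc7)C(=O)O[C@@H]1C=3 | intermediate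
14 | (1S,4aR,10bS)-8,9,10-tris(benzyloxy)-6-oxo-1,2,4a,10b-tetrahydro-6H-benzo[c]chromene-1-carboperoxoic acid | C3C[C@H](C(=O)OO)[C@H]1c2c(cc(OCc5ccccc5)c(OCc6ccccc6)c2OCc7ccccc7)C(=O)O[C@@H]1C=3 | intermediate
15 | (1S,4aR,10bS)-8,9,10-tris(benzyloxy)-6-oxo-1,2,4a,10b-tetrahydro-6H-benzo[c]chromene-1-carboxylic acid | C3C[C@H](C(=O)O)[C@H]1c2c(cc(OCc5ccccc5)c(OCc6ccccc6)c2OCc7ccccc7)C(=O)O[C@@H]1C=3 | intermediate
16 | secondary ozonide (1,2,4-trioxolane) of 15, acetal carbons undefined | C34C[C@H](C(=O)O)[C@H]1c2c(cc(OCc5ccccc5)c(OCc6ccccc6)c2OCc7ccccc7)C(=O)O[C@@H]1C(OO3)O4 | intermediate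
17 | (2S)-2-[(3S,4S)-5,6,7-tris(benzyloxy)-3-formyl-1-oxo-3,4-dihydro-1H-isochromen-4-yl]-4-oxobutanoic acid | O=CC[C@H](C(=O)O)[C@H]1c2c(cc(OCc5ccccc5)c(OCc6ccccc6)c2OCc7ccccc7)C(=O)O[C@@H]1C=O | intermediate
18 | (2S)-2-[(3S,4S)-5,6,7-tris(benzyloxy)-3-carboxy-1-oxo-3,4-dihydro-1H-isochromen-4-yl]butanedioic acid | O=C(O)C[C@H](C(=O)O)[C@H]1c2c(cc(OCc5ccccc5)c(OCc6ccccc6)c2OCc7ccccc7)C(=O)O[C@@H]1C(=O)O | intermediate
19 | chebulic acid | O=C(O)C[C@H](C(=O)O)[C@H]1c2c(cc(O)c(O)c2O)C(=O)O[C@@H]1C(=O)O | target

## Step count and least certain steps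

- Total step count: 11.
- Longest linear sequence: 10 (steps 1, 2, 4, 5, 6, 7, 8, 9, 10, 11, from 1). Step 3 is the convergent branch.

**Step 7 (key step).**
- Most likely failure: the cycloaddition does not keep pace with Lewis acid-induced decay of the enol ester.
- The ester has to leave its favoured Z rotamer, and the benzoate must twist out of conjugation.
- The acyloxy donor sits on the diene terminus where it gives no polar assistance.
- During a long exposure the aluminium reagent can ionise the enol ester or the allylic lactone. The neighbouring ester carbonyl can also add reversibly to the activated C4.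
- A second risk is erosion of the endo preference by the peri C5 benzyloxy group.
- Fallback (sets out from 10, returns at 18): the diene is made polarity-matched and much more electron-rich.
  - Acid chloride 10 acylates the primary hydroxyl of commercial but-3-ene-1,2-diol (pyridine, CH2Cl2, −20 °C) to give the 2-hydroxybut-3-enyl ester F1.
  - Dess–Martin oxidation gives the 2-oxobut-3-enyl ester F2.
  - TBSOTf/Et3N enolises the only enolisable position and should give the (1Z)-2-silyloxybutadienyl ester F3, with the acyloxy group again on the outside of the diene.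
  - The 2-silyloxy donor makes D1 the nucleophilic terminus, so the tether-enforced D1–C4 bond is now the one that polar effects favour.
  - With the same chelate at −78 °C the closure, concerted or as a Mukaiyama–Michael/Michael sequence, should give the silyl enol ether adduct F4.
  - Ozonolysis of the enol ether C=C (Me2S work-up) gives the aldehyde acid F5, and Pinnick oxidation gives the diacid imide F6.
  - Hydroperoxide cleavage of the auxiliary then gives 18.

**Step 6.**
- Most likely failure: loss of chemoselectivity of the dienolate or of residual tert-butoxide. This could take the form of attack on the imide, Michael addition to C4, C-acylation, or erosion of the E geometry, because a strong oxyanion meets a substrate with three electrophilic sites.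
- Fallback (sets out from 8, returns at 12): acid 8 is converted with DAST (CH2Cl2, 0 °C) into the acyl fluoride F7. This is combined with commercial (E)-1-(trimethylsilyloxy)buta-1,3-diene and a catalytic anhydrous fluoride source (TBAT, THF, −78 to 0 °C). The fluoride-catalysed silyl-to-acyl exchange on oxygen should keep the E geometry and needs no free alkoxide base.

**Step 4.**
- Most likely failure: slow insertion at the di-ortho-substituted, electron-rich arylpalladium species. Protodeiodination and polymerisation of 6 would then take over.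
- Fallback (sets out from 3 and 4, returns at 7): olefination replaces the cross-coupling.
  - Iodine–magnesium exchange of 3 (iPrMgCl·LiCl, THF, −40 °C) gives the arylmagnesium chloride F8.
  - DMF converts F8 into the aldehyde F9.
  - 4 is acylated with commercial diethylphosphonoacetic acid (DCC, DMAP) to give the phosphonate imide F10.
  - Horner–Wadsworth–Emmons olefination of F9 with F10 (LiCl, iPr2NEt, MeCN) should give 7 as the E isomer.

**Step 8.**
- Most likely failure: attack of hydroperoxide at the lactone carbonyl or at the ring carbamate of the auxiliary, because the exocyclic carbonyl is flanked by the bulky C10b aryl group.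
- Fallback (sets out from 13, returns at 15): a soft nucleophile is used. Lithium ethanethiolate (EtSH, nBuLi, THF, 0 °C) converts the imide into the S-ethyl thioester F11. Silver-assisted hydrolysis (AgNO3, THF/H2O) releases 15 under nearly neutral conditions.

**Step 9.**
- Most likely failure: over-oxidation, that is ozone attack on the tris(benzyloxy)arene or on benzylic C–H bonds once the alkene is used up. Epimerisation at C3 during handling of the dialdehyde is a further risk.
- Fallback (sets out from 15, returns at 17): catalytic osmylation (OsO4, NMO, acetone/H2O), which does not touch arenes or ethers, gives the cis-diol F12. Its two new centres are immaterial. Glycol cleavage with NaIO4 (THF/H2O) gives 17, which is taken directly into step 10.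

## Further compounds

F1 | step 7 | 2-hydroxybut-3-en-1-yl 3,4,5-tris(benzyloxy)-2-{(1E)-3-[(4S)-4-benzyl-2-oxo-1,3-oxazolidin-3-yl]-3-oxoprop-1-en-1-yl}benzoate (both carbinol epimers) | C=CC(O)COC(=O)c1cc(OCc2ccccc2)c(OCc2ccccc2)c(OCc2ccccc2)c1/C=C/C(=O)N3[C@@H](Cc4ccccc4)COC3=O
F2 | step 7 | 2-oxobut-3-en-1-yl 3,4,5-tris(benzyloxy)-2-{(1E)-3-[(4S)-4-benzyl-2-oxo-1,3-oxazolidin-3-yl]-3-oxoprop-1-en-1-yl}benzoate | C=CC(=O)COC(=O)c1cc(OCc2ccccc2)c(OCc2ccccc2)c(OCc2ccccc2)c1/C=C/C(=O)N3[C@@H](Cc4ccccc4)COC3=O
F3 | step 7 | (1Z)-2-(tert-butyldimethylsilyloxy)buta-1,3-dien-1-yl 3,4,5-tris(benzyloxy)-2-{(1E)-3-[(4S)-4-benzyl-2-oxo-1,3-oxazolidin-3-yl]-3-oxoprop-1-en-1-yl}benzoate | C=C/C(O[Si](C)(C)C(C)(C)C)=C/OC(=O)c1cc(OCc2ccccc2)c(OCc2ccccc2)c(OCc2ccccc2)c1/C=C/C(=O)N3[C@@H](Cc4ccccc4)COC3=O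
F4 | step 7 | (4S)-4-benzyl-3-{[(1S,4aS,10bS)-8,9,10-tris(benzyloxy)-4-(tert-butyldimethylsilyloxy)-6-oxo-1,2,4a,10b-tetrahydro-6H-benzo[c]chromen-1-yl]carbonyl}-1,3-oxazolidin-2-one | C3C[C@H](C(=O)N4[C@@H](Cc8ccccc8)COC4=O)[C@H]1c2c(cc(OCc5ccccc5)c(OCc6ccccc6)c2OCc7ccccc7)C(=O)O[C@@H]1C=3O[Si](C)(C)C(C)(C)C
F5 | step 7 | (3S,4S)-5,6,7-tris(benzyloxy)-4-{(2S)-1-[(4S)-4-benzyl-2-oxo-1,3-oxazolidin-3-yl]-1,4-dioxobutan-2-yl}-1-oxo-3,4-dihydro-1H-isochromene-3-carboxylic acid | O=CC[C@H](C(=O)N4[C@@H](Cc8ccccc8)COC4=O)[C@H]1c2c(cc(OCc5ccccc5)c(OCc6ccccc6)c2OCc7ccccc7)C(=O)O[C@@H]1C(=O)O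
F6 | step 7 | (3S,4S)-5,6,7-tris(benzyloxy)-4-{(2S)-1-[(4S)-4-benzyl-2-oxo-1,3-oxazolidin-3-yl]-3-carboxy-1-oxopropan-2-yl}-1-oxo-3,4-dihydro-1H-isochromene-3-carboxylic acid | O=C(O)C[C@H](C(=O)N4[C@@H](Cc8ccccc8)COC4=O)[C@H]1c2c(cc(OCc5ccccc5)c(OCc6ccccc6)c2OCc7ccccc7)C(=O)O[C@@H]1C(=O)O
F7 | step 6 | 3,4,5-tris(benzyloxy)-2-{(1E)-3-[(4S)-4-benzyl-2-oxo-1,3-oxazolidin-3-yl]-3-oxoprop-1-en-1-yl}benzoyl fluoride | FC(=O)c1cc(OCc2ccccc2)c(OCc2ccccc2)c(OCc2ccccc2)c1/C=C/C(=O)N3[C@@H](Cc4ccccc4)COC3=O
F8 | step 4 | [2,3,4-tris(benzyloxy)-6-(tert-butoxycarbonyl)phenyl]magnesium chloride | CC(C)(C)OC(=O)c1cc(OCc2ccccc2)c(OCc2ccccc2)c(OCc2ccccc2)c1[Mg]Cl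
F9 | step 4 | tert-butyl 3,4,5-tris(benzyloxy)-2-formylbenzoate | CC(C)(C)OC(=O)c1cc(OCc2ccccc2)c(OCc2ccccc2)c(OCc2ccccc2)c1C=O
F10 | step 4 | diethyl {2-[(4S)-4-benzyl-2-oxo-1,3-oxazolidin-3-yl]-2-oxoethyl}phosphonate | CCOP(=O)(OCC)CC(=O)N1[C@@H](Cc2ccccc2)COC1=O
F11 | step 8 | S-ethyl (1S,4aR,10bS)-8,9,10-tris(benzyloxy)-6-oxo-1,2,4a,10b-tetrahydro-6H-benzo[c]chromene-1-carbothioate | C3C[C@H](C(=O)SCC)[C@H]1c2c(cc(OCc5ccccc5)c(OCc6ccccc6)c2OCc7ccccc7)C(=O)O[C@@H]1C=3
F12 | step 9 | (1S,4aS,10bS)-8,9,10-tris(benzyloxy)-3,4-cis-dihydroxy-6-oxo-1,2,3,4,4a,10b-hexahydro-6H-benzo[c]chromene-1-carboxylic acid (carbinol centres undefined) | OC3C[C@H](C(=O)O)[C@H]1c2c(cc(OCc5ccccc5)c(OCc6ccccc6)c2OCc7ccccc7)C(=O)O[C@@H]1C3O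
A1 | alternative 1 | benzyl 5,6,7-tris(benzyloxy)-1-oxo-1H-isochromene-3-carboxylate | O=C(OCc1ccccc1)C1=Cc2c(cc(OCc3ccccc3)c(OCc3ccccc3)c2OCc2ccccc2)C(=O)O1
A2 | alternative 2 | benzyl (2E)-3-[2,3,4-tris(benzyloxy)-6-(tert-butoxycarbonyl)phenyl]prop-2-en-1-yl butanedioate | CC(C)(C)OC(=O)c1cc(OCc2ccccc2)c(OCc2ccccc2)c(OCc2ccccc2)c1/C=C/COC(=O)CCC(=O)OCc1ccccc1
A3 | alternative 2 | (2S,3S)-2-[2-(benzyloxy)-2-oxoethyl]-3-[2,3,4-tris(benzyloxy)-6-(tert-butoxycarbonyl)phenyl]pent-4-enoic acid | O=C(OCc3ccccc3)C[C@H](C(=O)O)[C@H](C=C)c1c(cc(OCc2ccccc2)c(OCc2ccccc2)c1OCc1ccccc1)C(=O)OC(C)(C)C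
A4 | alternative 3 | (4R)-4-(tert-butyldimethylsilyloxy)cyclopent-2-en-1-one | O=C1C=C[C@H](O[Si](C)(C)C(C)(C)C)C1
A5 | alternative 3 | all-trans (2,3-trans-3,4-trans) tert-butyl 3,4,5-tris(benzyloxy)-2-[2-(2-tert-butoxy-2-oxoethyl)-5-(tert-butyldimethylsilyloxy)-3-oxocyclopentyl]benzoate | O=C(OC(C)(C)C)C[C@@H]3[C@@H](c1c(cc(OCc2ccccc2)c(OCc2ccccc2)c1OCc1ccccc1)C(=O)OC(C)(C)C)[C@H](O[Si](C)(C)C(C)(C)C)CC3=O
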